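**Assumptions:** Locants C1–C15 in names and comments are the germacrane locants of the target (C6 = lactone O–CH, C7 = ring-fusion CH, C8 = isobutyrate carbon, C9 = acetate carbon, C10/C14 = enoate, C4/C15 = CH2OH-bearing olefin). But-3-enylzinc bromide, Red-Al, (+)-Ipc2BOMe, Me2BBr and Grubbs II are bought. The route is a paper design; the selectivities claimed are expected from the reasoning given in each step, not demonstrated.

## Retrosynthetic overview

1. Target 31 ⇐ desilylation of 30 ⇐ ring-closing metathesis at C1=C10 of open-chain triene 29; the ten-membered ring is formed last.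
2. 29 ⇐ MOM→isobutyrate exchange on γ-lactone 26 ⇐ translactonisation/acetylation of δ-lactone adduct 24; the γ-lactone is the second ring, made from the first.
3. 24 ⇐ zinc Barbier union at C6–C7 of enal 7 (C1–C6, C15) with bromomethyl pentenolide 22 (C7–C14); this sets C6 and C7.
4. 22 ⇐ ring-closing metathesis (δ-lactone, first ring) of ester 21 ⇐ hydroxy acrylate 18 + acid chloride 20; 18 ⇐ Brown γ-alkoxyallylboration of 2-bromoacrolein (sets C8, C9), then methoxycarbonylation.
5. 7 ⇐ but-2-yne-1,4-diol by hydroalumination–iodination and Negishi coupling (sets the C4=C5 geometry).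

## Route

Step 1
Reactants: 1 but-2-yne-1,4-diol
Product: 2 4-{[tert-butyl(diphenyl)silyl]oxy}but-2-yn-1-ol
Conditions: 1 (3 equiv), TBDPSCl (1 equiv), imidazole, DMF, 0 °C → rt
Reagents that add atoms: tert-butyl(chloro)diphenylsilane, CC(C)(C)[Si](Cl)(c1ccccc1)c1ccccc1
Why: Silyl ether formation on a symmetrical primary diol used in excess gives the mono-ether and leaves one propargylic OH free to direct the next step.

Step 2
Reactants: 2 4-{[tert-butyl(diphenyl)silyl]oxy}but-2-yn-1-ol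
Product: 4 (2Z)-4-{[tert-butyl(diphenyl)silyl]oxy}-3-iodobut-2-en-1-ol, via cyclic alkenylaluminate 3 (not isolated)
Conditions: Red-Al (1.5 equiv), THF, 0 °C; then I2, −78 → 0 °C; aq Rochelle salt/Na2S2O3
Reagents that add atoms: iodine, II
Why: Hydroxyl-directed trans-hydroalumination puts hydride on the proximal and aluminium on the distal alkyne carbon, and iodinolysis with retention gives the (Z)-iodide with C6 cis to iodine, which fixes the later C4=C5 geometry.

Step 3
Reactants: 4 (2Z)-4-{[tert-butyl(diphenyl)silyl]oxy}-3-iodobut-2-en-1-ol; 5 but-3-enylzinc bromide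
Product: 6 (2E)-3-({[tert-butyl(diphenyl)silyl]oxy}methyl)hepta-2,6-dien-1-ol
Conditions: 5 (2.5 equiv), Pd(PPh3)4 (5 mol%), THF, rt → 45 °C
Reagents that add atoms: none
Why: Negishi sp2–sp3 cross-coupling replaces iodine by the butenyl chain with retention, so C6 ends cis to C3 and trans to the silyloxymethyl group as in the target.

Step 4
Reactants: 6 (2E)-3-({[tert-butyl(diphenyl)silyl]oxy}methyl)hepta-2,6-dien-1-ol
Product: 7 (2E)-3-({[tert-butyl(diphenyl)silyl]oxy}methyl)hepta-2,6-dienal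
Conditions: MnO2 (15 equiv), CH2Cl2, rt
Reagents that add atoms: none
Why: Chemoselective allylic oxidation with MnO2 gives the enal under neutral conditions that do not isomerise the trisubstituted double bond.

Step 5
Reactants: 8 acrolein
Product: 10 2-bromoprop-2-enal, via 2,3-dibromopropanal 9 (not isolated)
Conditions: Br2, CH2Cl2, −78 → 0 °C; then Et3N, 0 °C
Reagents that add atoms: bromine, BrBr
Why: Bromine addition to the C=C followed by E1cB dehydrobromination (addition–elimination) gives the α-bromoenal.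

Step 6
Reactants: 11 prop-2-en-1-ol
Product: 12 3-(methoxymethoxy)prop-1-ene
Conditions: MOMCl, iPr2NEt, CH2Cl2, 0 °C → rt
Reagents that add atoms: chloromethyl methyl ether, COCCl
Why: O-Alkylation (MOM protection) gives the allyl ether needed for γ-alkoxyallyl metalation.

Step 7
Reactants: 12 3-(methoxymethoxy)prop-1-ene; 10 2-bromoprop-2-enal
Product: 17 (3R,4S)-2-bromo-4-(methoxymethoxy)hexa-1,5-dien-3-ol, via (Z)-3-(methoxymethoxy)allyllithium 13 (not isolated), via lithium methoxyborate complex 14 (not isolated), via (Z)-alkoxyallyl-diisopinocampheylborane 15 (not isolated), via diisopinocampheylborinate ester 16 (not isolated)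
Conditions: s-BuLi, THF, −78 °C; (+)-Ipc2BOMe [from (−)-α-pinene], −78 °C; BF3·OEt2; 10, −78 °C, 3 h; then ethanolamine, rt
Reagents that add atoms: none
Why: In this Brown asymmetric γ-alkoxyallylboration the (Z)-alkoxyallylborane reacts through a chair Zimmerman–Traxler transition state to give the syn (threo) mono-protected diol, and the isopinocampheyl groups from (−)-α-pinene select the aldehyde face that gives 3R,4S (the future C9 and C8).

Step 8
Reactants: 17 (3R,4S)-2-bromo-4-(methoxymethoxy)hexa-1,5-dien-3-ol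
Product: 18 methyl (3S,4S)-3-hydroxy-4-(methoxymethoxy)-2-methylidenehex-5-enoate
Conditions: Pd(OAc)2 (5 mol%), dppf (6 mol%), CO (1 atm), Et3N, MeOH/DMF, 60 °C
Reagents that add atoms: carbon monoxide, [C-]#[O+]; methanol, CO
Why: Palladium-catalysed methoxycarbonylation of the alkenyl bromide (oxidative addition, CO insertion, methanolysis) gives the Morita–Baylis–Hillman-type acrylate without touching the stereocentres (the descriptor at C3 changes only by CIP priority).

Step 9
Reactants: 19 2-(bromomethyl)prop-2-enoic acid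
Product: 20 2-(bromomethyl)prop-2-enoyl chloride
Conditions: (COCl)2, DMF (cat.), CH2Cl2, 0 °C → rt; evaporate
Reagents that add atoms: oxalyl chloride, O=C(Cl)C(=O)Cl
Why: Acid chloride formation under Vilsmeier catalysis leaves the allylic bromide intact, and the acid has no α-hydrogen for ketene formation.

Step 10
Reactants: 18 methyl (3S,4S)-3-hydroxy-4-(methoxymethoxy)-2-methylidenehex-5-enoate; 20 2-(bromomethyl)prop-2-enoyl chloride
Product: 21 methyl (3S,4S)-3-{[2-(bromomethyl)prop-2-enoyl]oxy}-4-(methoxymethoxy)-2-methylidenehex-5-enoate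
Conditions: iPr2NEt, CH2Cl2, −20 → 0 °C
Reagents that add atoms: none
Why: Esterification of the only free hydroxyl (O9) with a hindered, non-nucleophilic base attaches the future C11–C13 unit and differentiates O9 from the MOM-protected O8.

Step 11
Reactants: 21 methyl (3S,4S)-3-{[2-(bromomethyl)prop-2-enoyl]oxy}-4-(methoxymethoxy)-2-methylidenehex-5-enoate
Product: 22 methyl 2-[(2S,3S)-5-(bromomethyl)-3-(methoxymethoxy)-6-oxo-3,6-dihydro-2H-pyran-2-yl]prop-2-enoate
Conditions: Grubbs II (5 mol%), CH2Cl2 (5 mM), 40 °C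
Reagents that add atoms: none
Why: Ring-closing metathesis between the vinyl group and the tethered 2-substituted acrylate closes the six-membered unsaturated lactone, which locks C8 cis to the carbonyl across C7=C11 and holds the 8-OMOM and the C9 substituent cis on the ring.

Step 12
Reactants: 22 methyl 2-[(2S,3S)-5-(bromomethyl)-3-(methoxymethoxy)-6-oxo-3,6-dihydro-2H-pyran-2-yl]prop-2-enoate; 7 (2E)-3-({[tert-butyl(diphenyl)silyl]oxy}methyl)hepta-2,6-dienal
Product: 24 methyl 2-[(2S,3S,4S)-4-[(1R,2E)-3-({[tert-butyl(diphenyl)silyl]oxy}methyl)-1-hydroxyhepta-2,6-dien-1-yl]-3-(methoxymethoxy)-5-methylidene-6-oxooxan-2-yl]prop-2-enoate, via allylzinc bromide 23 (not isolated)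
Conditions: Zn dust, THF/sat. aq NH4Cl (2:1), 0 °C → rt
Reagents that add atoms: none
Why: In this zinc Barbier allylation the ring-locked (E-type) allylzinc adds through a chair transition state at ring carbon C7 (SE2') on the face anti to the cis 8-OMOM and C9 substituents, which gives the anti adduct with 6R,7S configuration and the exocyclic methylene.

Step 13
Reactants: 24 δ-lactone adduct (name as in step 12)
Product: 26 methyl (3S,4S)-3-(acetyloxy)-4-[(2R,3S)-2-[(1E)-2-({[tert-butyl(diphenyl)silyl]oxy}methyl)hexa-1,5-dien-1-yl]-4-methylidene-5-oxooxolan-3-yl]-4-(methoxymethoxy)-2-methylidenebutanoate, via γ-lactone 9-alcohol 25 (not isolated)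
Conditions: DBU (0.2 equiv), CH2Cl2, rt; then Ac2O, pyridine, DMAP (cat.), 0 °C
Reagents that add atoms: acetic anhydride, CC(=O)OC(C)=O
Why: Base-catalysed translactonisation moves the acyl group from O9 to O6 because the trans-disubstituted α-methylene-γ-butyrolactone is more stable than the crowded δ-lactone, and the freed 9-OH is acetylated in the same pot without change at any stereocentre.

Step 14
Reactants: 26 γ-lactone 9-acetate 8-MOM ether (name as in step 13)
Product: 28 methyl (3S,4S)-3-(acetyloxy)-4-[(2R,3R)-2-[(1E)-2-({[tert-butyl(diphenyl)silyl]oxy}methyl)hexa-1,5-dien-1-yl]-4-methylidene-5-oxooxolan-3-yl]-4-hydroxy-2-methylidenebutanoate, via bromomethyl ether 27 (not isolated)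
Conditions: Me2BBr, CH2Cl2, −78 °C; then sat. aq NaHCO3/THF
Reagents that add atoms: none
Why: Lewis-acid acetal cleavage with Me2BBr at −78 °C (bromomethyl ether, hydrolysed on work-up) frees the 8-OH while the silyl ether, the acetate and both Michael acceptors survive (the 3R label at C7 is a CIP change only).

Step 15
Reactants: 28 8-alcohol (name as in step 14)
Product: 29 methyl (3S,4S)-3-(acetyloxy)-4-[(2R,3S)-2-[(1E)-2-({[tert-butyl(diphenyl)silyl]oxy}methyl)hexa-1,5-dien-1-yl]-4-methylidene-5-oxooxolan-3-yl]-2-methylidene-4-[(2-methylpropanoyl)oxy]butanoate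
Conditions: i-PrCOCl, pyridine, DMAP (cat.), CH2Cl2, 0 °C
Reagents that add atoms: 2-methylpropanoyl chloride, CC(C)C(=O)Cl
Why: DMAP-catalysed acylation of the secondary alcohol installs the isobutyrate faster than acetyl migration from O9 can occur.

Step 16
Reactants: 29 open-chain triene (name as in step 15)
Product: 30 methyl (1(10)E,4E,6R,7S,8S,9S)-9-acetoxy-15-{[tert-butyl(diphenyl)silyl]oxy}-8-(2-methylpropanoyloxy)germacra-1(10),4,11(13)-trien-12,6-olid-14-oate
Conditions: Grubbs II (20 mol%, in portions), toluene (1 mM), 80 °C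
Reagents that add atoms: none
Why: In this ring-closing metathesis the catalyst loads on the terminal alkene and closes onto the 2-substituted acrylate to form the ten-membered ring, where the new enoate is expected to be ring-cis (1(10)E), while closure onto the lactone methylene would give an anti-Bredt bridgehead alkene.

Step 17
Reactants: 30 15-O-TBDPS macrocycle (name as in step 16)
Product: 31 methyl (1(10)E,4E,6R,7S,8S,9S)-9-acetoxy-15-hydroxy-8-(2-methylpropanoyloxy)germacra-1(10),4,11(13)-trien-12,6-olid-14-oate (CNP0242134.2)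
Conditions: HF·pyridine, THF/pyridine, 0 °C → rt
Reagents that add atoms: none
Why: Buffered fluoride desilylation removes the TBDPS group without acyl migration or conjugate addition and gives the target.

## Compound list

1 | but-2-yne-1,4-diol | OCC#CCO | starting material
2 | 4-{[tert-butyl(diphenyl)silyl]oxy}but-2-yn-1-ol | OCC#CCO[Si](c1ccccc1)(c1ccccc1)C(C)(C)C | intermediate
3 | cyclic alkenylaluminate (sodium salt, five-membered O–Al–C=C ring) | [Na+].COCCO[Al-]1(OCCOC)OCC=C1CO[Si](c2ccccc2)(c2ccccc2)C(C)(C)C | intermediate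
4 | (2Z)-4-{[tert-butyl(diphenyl)silyl]oxy}-3-iodobut-2-en-1-ol | OC/C=C(\I)CO[Si](c1ccccc1)(c1ccccc1)C(C)(C)C | intermediate
5 | but-3-enylzinc bromide | C=CCC[Zn]Br | starting material
6 | (2E)-3-({[tert-butyl(diphenyl)silyl]oxy}methyl)hepta-2,6-dien-1-ol | OC/C=C(/CO[Si](c1ccccc1)(c1ccccc1)C(C)(C)C)CCC=C | intermediate
7 | (2E)-3-({[tert-butyl(diphenyl)silyl]oxy}methyl)hepta-2,6-dienal | O=C/C=C(/CO[Si](c1ccccc1)(c1ccccc1)C(C)(C)C)CCC=C | intermediate
8 | acrolein | C=CC=O | starting material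
9 | 2,3-dibromopropanal | O=CC(Br)CBr | intermediate
10 | 2-bromoprop-2-enal | C=C(Br)C=O | intermediate
11 | prop-2-en-1-ol | C=CCO | starting material
12 | 3-(methoxymethoxy)prop-1-ene | C=CCOCOC | intermediate
13 | (Z)-3-(methoxymethoxy)allyllithium | [Li]C/C=C\OCOC | intermediate
14 | lithium [(Z)-3-(methoxymethoxy)allyl](methoxy)diisopinocampheylborate | [Li+].COCO/C=C\C[B-](OC)([C@H]1C[C@H]2C[C@@H]([C@@H]1C)C2(C)C)[C@H]1C[C@H]2C[C@@H]([C@@H]1C)C2(C)C | intermediate
15 | [(Z)-3-(methoxymethoxy)allyl]diisopinocampheylborane | COCO/C=C\CB([C@H]1C[C@H]2C[C@@H]([C@@H]1C)C2(C)C)[C@H]1C[C@H]2C[C@@H]([C@@H]1C)C2(C)C | intermediate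
16 | diisopinocampheylborinate ester of 17 | C=C(Br)[C@H](OB([C@H]1C[C@H]2C[C@@H]([C@@H]1C)C2(C)C)[C@H]1C[C@H]2C[C@@H]([C@@H]1C)C2(C)C)[C@@H](OCOC)C=C | intermediate
17 | (3R,4S)-2-bromo-4-(methoxymethoxy)hexa-1,5-dien-3-ol | C=C(Br)[C@H](O)[C@@H](OCOC)C=C | intermediate
18 | methyl (3S,4S)-3-hydroxy-4-(methoxymethoxy)-2-methylidenehex-5-enoate | COC(=O)C(=C)[C@H](O)[C@@H](OCOC)C=C | intermediate
19 | 2-(bromomethyl)prop-2-enoic acid | OC(=O)C(=C)CBr | starting material
20 | 2-(bromomethyl)prop-2-enoyl chloride | ClC(=O)C(=C)CBr | intermediate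
21 | methyl (3S,4S)-3-{[2-(bromomethyl)prop-2-enoyl]oxy}-4-(methoxymethoxy)-2-methylidenehex-5-enoate | COC(=O)C(=C)[C@H](OC(=O)C(=C)CBr)[C@@H](OCOC)C=C | intermediate
22 | methyl 2-[(2S,3S)-5-(bromomethyl)-3-(methoxymethoxy)-6-oxo-3,6-dihydro-2H-pyran-2-yl]prop-2-enoate | COC(=O)C(=C)[C@@H]1OC(=O)C(CBr)=C[C@@H]1OCOC | intermediate
23 | allylzinc bromide derived from 22 | COC(=O)C(=C)[C@@H]1OC(=O)C(C[Zn]Br)=C[C@@H]1OCOC | intermediate
24 | methyl 2-[(2S,3S,4S)-4-[(1R,2E)-3-({[tert-butyl(diphenyl)silyl]oxy}methyl)-1-hydroxyhepta-2,6-dien-1-yl]-3-(methoxymethoxy)-5-methylidene-6-oxooxan-2-yl]prop-2-enoate | C=CCC/C(CO[Si](c1ccccc1)(c1ccccc1)C(C)(C)C)=C\[C@@H](O)[C@@H]2C(=C)C(=O)O[C@@H](C(=C)C(=O)OC)[C@H]2OCOC | intermediate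
25 | methyl (3S,4S)-4-[(2R,3S)-2-[(1E)-2-({[tert-butyl(diphenyl)silyl]oxy}methyl)hexa-1,5-dien-1-yl]-4-methylidene-5-oxooxolan-3-yl]-3-hydroxy-4-(methoxymethoxy)-2-methylidenebutanoate | C=C1C(=O)O[C@H](/C=C(/CO[Si](c2ccccc2)(c2ccccc2)C(C)(C)C)CCC=C)[C@H]1[C@H](OCOC)[C@@H](O)C(=C)C(=O)OC | intermediate
26 | methyl (3S,4S)-3-(acetyloxy)-4-[(2R,3S)-2-[(1E)-2-({[tert-butyl(diphenyl)silyl]oxy}methyl)hexa-1,5-dien-1-yl]-4-methylidene-5-oxooxolan-3-yl]-4-(methoxymethoxy)-2-methylidenebutanoate | C=C1C(=O)O[C@H](/C=C(/CO[Si](c2ccccc2)(c2ccccc2)C(C)(C)C)CCC=C)[C@H]1[C@H](OCOC)[C@@H](OC(C)=O)C(=C)C(=O)OC | intermediate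
27 | 8-O-bromomethyl ether corresponding to 26 (OCH2Br in place of OCH2OMe) | C=C1C(=O)O[C@H](/C=C(/CO[Si](c2ccccc2)(c2ccccc2)C(C)(C)C)CCC=C)[C@H]1[C@H](OCBr)[C@@H](OC(C)=O)C(=C)C(=O)OC | intermediate
28 | methyl (3S,4S)-3-(acetyloxy)-4-[(2R,3R)-2-[(1E)-2-({[tert-butyl(diphenyl)silyl]oxy}methyl)hexa-1,5-dien-1-yl]-4-methylidene-5-oxooxolan-3-yl]-4-hydroxy-2-methylidenebutanoate | C=C1C(=O)O[C@H](/C=C(/CO[Si](c2ccccc2)(c2ccccc2)C(C)(C)C)CCC=C)[C@H]1[C@H](O)[C@@H](OC(C)=O)C(=C)C(=O)OC | intermediate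
29 | methyl (3S,4S)-3-(acetyloxy)-4-[(2R,3S)-2-[(1E)-2-({[tert-butyl(diphenyl)silyl]oxy}methyl)hexa-1,5-dien-1-yl]-4-methylidene-5-oxooxolan-3-yl]-2-methylidene-4-[(2-methylpropanoyl)oxy]butanoate | C=C1C(=O)O[C@H](/C=C(/CO[Si](c2ccccc2)(c2ccccc2)C(C)(C)C)CCC=C)[C@H]1[C@H](OC(=O)C(C)C)[C@@H](OC(C)=O)C(=C)C(=O)OC | intermediate
30 | methyl (1(10)E,4E,6R,7S,8S,9S)-9-acetoxy-15-{[tert-butyl(diphenyl)silyl]oxy}-8-(2-methylpropanoyloxy)germacra-1(10),4,11(13)-trien-12,6-olid-14-oate | C=C1C(=O)O[C@@H]2/C=C(/CO[Si](c3ccccc3)(c3ccccc3)C(C)(C)C)CC/C=C(/C(=O)OC)[C@H](OC(C)=O)[C@@H](OC(=O)C(C)C)[C@@H]12 | intermediate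
31 | methyl (1(10)E,4E,6R,7S,8S,9S)-9-acetoxy-15-hydroxy-8-(2-methylpropanoyloxy)germacra-1(10),4,11(13)-trien-12,6-olid-14-oate (CNP0242134.2) | C=C1C(=O)O[C@@H]2/C=C(/CO)CC/C=C(/C(=O)OC)[C@H](OC(C)=O)[C@@H](OC(=O)C(C)C)[C@@H]12 | target

## Step count and risks

Total step count: 17.
Longest linear sequence: 11 steps (step 5 or 6, then 7, 8, 10, 11, 12, 13, 14, 15, 16, 17). The enal branch (steps 1–4) and the acid chloride (step 9) are separate arms.

Three steps most likely to fail:

**Step 16 (ten-membered ring closure onto a hindered 2-substituted acrylate).** The fallback sets out from 22 and 7 and comes back at 30, with the two C–C bond formations in reverse order. Cross-metathesis of 7 (3 equiv) with the acrylate of 22 (Hoveyda–Grubbs II, CH2Cl2, 40 °C; thermodynamic E-enoate) gives the open-chain enoate aldehyde F1. An intramolecular zinc Barbier allylation under high dilution (Zn, THF/aq NH4Cl, 2 mM) then closes the ten-membered ring at C6–C7 to the bridged macrocyclic δ-lactone alcohol F2. DBU followed by Ac2O/pyridine gives the macrocyclic γ-lactone 9-acetate 8-MOM ether F3, Me2BBr gives the macrocyclic 8-alcohol F4, and isobutyryl chloride/pyridine returns 30.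

**Step 12 (Barbier union).** The risks are 1,4-elimination or protonation of the allylzinc, attack through C13, and leakage of the anti/facial selectivity. The fallback sets out from 22 and comes back at 24. Palladium-catalysed borylation of the allylic bromide (B2pin2, Pd2(dba)3, toluene, 60 °C) gives the isolable allylboronate F5. F5 is heated with 7 in toluene (80 °C, or Sc(OTf)3 catalysis at rt) so that the allylation runs through a closed six-membered boron transition state with the same ring-locked geometry, and hydrolytic work-up gives 24.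

**Step 7 (alkoxyallylboration of the labile, highly electrophilic 2-bromoacrolein).** The fallback sets out from 12 and comes back at 18. Borane 15 is made as before and added to commercial 3-(trimethylsilyl)propynal to give (3S,4S)-4-(methoxymethoxy)-1-(trimethylsilyl)hex-5-en-1-yn-3-ol F6. K2CO3/MeOH gives the terminal alkyne (3S,4S)-4-(methoxymethoxy)hex-5-en-1-yn-3-ol F7. Markovnikov hydromethoxycarbonylation (Pd(OAc)2, 2-pyridyldiphenylphosphine, catalytic MsOH, CO, MeOH, 45 °C) then gives 18 directly.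

## Further compounds

F1 | step 16 | methyl (2E,6E)-2-[(2S,3S)-5-(bromomethyl)-3-(methoxymethoxy)-6-oxo-3,6-dihydro-2H-pyran-2-yl]-6-({[tert-butyl(diphenyl)silyl]oxy}methyl)-8-oxoocta-2,6-dienoate | O=C/C=C(/CO[Si](c1ccccc1)(c1ccccc1)C(C)(C)C)CC/C=C(/C(=O)OC)[C@@H]2OC(=O)C(CBr)=C[C@@H]2OCOC
F2 | step 16 | methyl (1(10)E,4E,6R,7S,8S,9S)-15-{[tert-butyl(diphenyl)silyl]oxy}-6-hydroxy-8-(methoxymethoxy)germacra-1(10),4,11(13)-trien-12,9-olid-14-oate (bridged δ-lactone) | O[C@@H]1/C=C(/CO[Si](c3ccccc3)(c3ccccc3)C(C)(C)C)CC/C=C(/C(=O)OC)[C@@H]2OC(=O)C(=C)[C@@H]1[C@@H]2OCOC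
F3 | step 16 | methyl (1(10)E,4E,6R,7S,8S,9S)-9-acetoxy-15-{[tert-butyl(diphenyl)silyl]oxy}-8-(methoxymethoxy)germacra-1(10),4,11(13)-trien-12,6-olid-14-oate | C=C1C(=O)O[C@@H]2/C=C(/CO[Si](c3ccccc3)(c3ccccc3)C(C)(C)C)CC/C=C(/C(=O)OC)[C@H](OC(C)=O)[C@@H](OCOC)[C@@H]12
F4 | step 16 | methyl (1(10)E,4E,6R,7R,8S,9S)-9-acetoxy-15-{[tert-butyl(diphenyl)silyl]oxy}-8-hydroxygermacra-1(10),4,11(13)-trien-12,6-olid-14-oate | C=C1C(=O)O[C@@H]2/C=C(/CO[Si](c3ccccc3)(c3ccccc3)C(C)(C)C)CC/C=C(/C(=O)OC)[C@H](OC(C)=O)[C@@H](O)[C@@H]12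
F5 | step 12 | methyl 2-[(2S,3S)-3-(methoxymethoxy)-6-oxo-5-[(4,4,5,5-tetramethyl-1,3,2-dioxaborolan-2-yl)methyl]-3,6-dihydro-2H-pyran-2-yl]prop-2-enoate | COC(=O)C(=C)[C@@H]1OC(=O)C(CB2OC(C)(C)C(C)(C)O2)=C[C@@H]1OCOC
F6 | step 7 | (3S,4S)-4-(methoxymethoxy)-1-(trimethylsilyl)hex-5-en-1-yn-3-ol | C[Si](C)(C)C#C[C@H](O)[C@@H](OCOC)C=C
F7 | step 7 | (3S,4S)-4-(methoxymethoxy)hex-5-en-1-yn-3-ol | C#C[C@H](O)[C@@H](OCOC)C=C
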